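**Assumption:** the target has no stereocentre and no stereogenic double bond, so "single enantiomer" is taken to mean the one achiral structure given; racemic or E/Z-mixed intermediates lose those elements later and are marked.

**Retrosynthetic overview**
1. Key disconnection: the resorcinol ring itself. A retro-[4+2] across C1–C2 and C5–C6 of the benzene ring gives a pyrrolyl ethynyl ketone and a 2-alkyl Chan-type 1-methoxy-1,3-bis(silyloxy)diene; this replaces the usual Friedel–Crafts acylation of a 2-alkylresorcinol.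
2. Diene: from methyl acetoacetate and 1-bromo-4-methylpentane (C-alkylation, then two silylations).
3. Ynone: from 4,5-dichloro-1H-pyrrole-2-carboxylic acid (Weinreb amide, then ethynylmagnesium bromide).
4. Ring order: the dichloropyrrole ring is bought intact; the benzene ring is formed last, in the final step, without protecting groups.

**Route**

Step 1
Reactants: 1 methyl acetoacetate (methyl 3-oxobutanoate); 2 1-bromo-4-methylpentane
Product: 3 methyl 2-acetyl-6-methylheptanoate (= methyl 2-(4-methylpentyl)-3-oxobutanoate, racemic)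
Conditions: NaH (1.4 equiv), 1 (1.5 equiv), THF/DMF 4:1, 0 °C, 30 min; then 2 (1.0 equiv), 65 °C, 16 h
Reagents that add atoms: none
Why: Acetoacetic ester alkylation, in which the sodium enolate of 1 displaces the unhindered primary bromide by SN2 at carbon, excess 1 suppresses dialkylation, and the racemic C2 stereocentre is erased in step 2.

Step 2
Reactants: 3 methyl 2-acetyl-6-methylheptanoate
Product: 4 methyl 2-(4-methylpentyl)-3-[(trimethylsilyl)oxy]but-2-enoate (E/Z mixture)
Conditions: TMSCl (1.8 equiv), Et3N (1.6 equiv), toluene, 23 °C, 72 h; filter, distil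
Reagents that add atoms: chlorotrimethylsilane, C[Si](C)(C)Cl
Why: Silyl enol ether formation by soft enolisation of the β-keto ester at the acidic C2–H gives the conjugated tetrasubstituted enol ether, the standard first stage of a Chan-diene preparation.

Step 3
Reactants: 4 methyl 2-(4-methylpentyl)-3-[(trimethylsilyl)oxy]but-2-enoate
Product: 5 1-methoxy-2-(4-methylpentyl)-1,3-bis[(trimethylsilyl)oxy]buta-1,3-diene (mixture of ketene acetal isomers, used crude)
Conditions: LiN(iPr)2 (1.3 equiv, commercial solution), THF, −78 °C, 1 h; TMSCl (1.5 equiv), −78 → 23 °C; pentane, filtration under argon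
Reagents that add atoms: chlorotrimethylsilane, C[Si](C)(C)Cl
Why: Vinylogous (γ-methyl) deprotonation of the β-silyloxy enoate followed by kinetic O-silylation of the dienolate gives the 1,3-bis(silyl enol ether), the second stage of the Chan-diene synthesis, which is precedented for 2-alkyl acetoacetates.

Step 4
Reactants: 6 4,5-dichloro-1H-pyrrole-2-carboxylic acid
Product: 8 4,5-dichloro-N-methoxy-N-methyl-1H-pyrrole-2-carboxamide, via acyl imidazole 7 (not isolated)
Conditions: 1,1'-carbonyldiimidazole (CDI, 1.2 equiv), THF, 23 °C, 1 h; then MeNH(OMe)·HCl (1.5 equiv), 23 °C, 16 h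
Reagents that add atoms: N,O-dimethylhydroxylamine hydrochloride, CNOC.Cl; 1,1'-carbonyldiimidazole, O=C(n1ccnc1)n1ccnc1 (its imidazolyl group is present in intermediate 7 only)
Why: Weinreb amide synthesis by CDI activation and aminolysis, run without added base so the N–H pyrrole acyl donor cannot dimerise to a pyrocoll.

Step 5
Reactants: 8 4,5-dichloro-N-methoxy-N-methyl-1H-pyrrole-2-carboxamide; 9 ethynylmagnesium bromide (HC≡CMgBr)
Product: 10 1-(4,5-dichloro-1H-pyrrol-2-yl)prop-2-yn-1-one
Conditions: 9 (3.0 equiv, 0.5 M in THF), THF, 0 → 23 °C, 3 h; cannulate into cold 1 M aq NaHSO4, 0 °C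
Reagents that add atoms: none
Why: Weinreb ketone synthesis, in which one equivalent of 9 deprotonates the pyrrole N–H, a second adds to give a stable magnesium chelate that blocks over-addition, and the inverse acidic quench protonates the released N,O-dimethylhydroxylamine before it can add to the ynone.

Step 6
Reactants: 5 1-methoxy-2-(4-methylpentyl)-1,3-bis[(trimethylsilyl)oxy]buta-1,3-diene; 10 1-(4,5-dichloro-1H-pyrrol-2-yl)prop-2-yn-1-one
Product: 13 (4,5-dichloro-1H-pyrrol-2-yl)[2,4-dihydroxy-3-(4-methylpentyl)phenyl]methanone, via cyclohexadiene cycloadduct 11 (not isolated), via aryl silyl ether 12 (not isolated)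
Conditions: 5 (2.5 equiv), toluene, 80 °C, 12 h; then 1 M HCl, THF, 23 °C, 1 h
Reagents that add atoms: none
Why: Diels–Alder benzannulation of a Chan-type diene with an ynone (Danishefsky-type resorcinol synthesis), in which the nucleophilic CH2 terminus of the diene bonds to the β-carbon of the ynone so that the ketene acetal carbon ends up next to the acyl-bearing carbon, loss of MeOSiMe3 and tautomerisation aromatise the ring to the 1-acyl-2,4-dihydroxy-3-alkyl pattern, and acid cleaves the remaining silyl ether to give the achiral target.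

**Compound list**
1 | methyl acetoacetate (methyl 3-oxobutanoate) | CC(=O)CC(=O)OC | starting material
2 | 1-bromo-4-methylpentane | CC(C)CCCBr | starting material
3 | methyl 2-acetyl-6-methylheptanoate (racemic) | CC(=O)C(CCCC(C)C)C(=O)OC | intermediate
4 | methyl 2-(4-methylpentyl)-3-[(trimethylsilyl)oxy]but-2-enoate (E/Z mixture) | COC(=O)C(CCCC(C)C)=C(C)O[Si](C)(C)C | intermediate
5 | 1-methoxy-2-(4-methylpentyl)-1,3-bis[(trimethylsilyl)oxy]buta-1,3-diene (isomer mixture at the ketene acetal) | C=C(O[Si](C)(C)C)C(CCCC(C)C)=C(OC)O[Si](C)(C)C | intermediate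
6 | 4,5-dichloro-1H-pyrrole-2-carboxylic acid | OC(=O)c1cc(Cl)c(Cl)[nH]1 | starting material
7 | (4,5-dichloro-1H-pyrrol-2-yl)(1H-imidazol-1-yl)methanone (acyl imidazole, not isolated) | O=C(c1cc(Cl)c(Cl)[nH]1)n1ccnc1 | intermediate
8 | 4,5-dichloro-N-methoxy-N-methyl-1H-pyrrole-2-carboxamide | CON(C)C(=O)c1cc(Cl)c(Cl)[nH]1 | intermediate
9 | ethynylmagnesium bromide | C#C[Mg]Br | starting material
10 | 1-(4,5-dichloro-1H-pyrrol-2-yl)prop-2-yn-1-one | C#CC(=O)c1cc(Cl)c(Cl)[nH]1 | intermediate
11 | (4,5-dichloro-1H-pyrrol-2-yl){6-methoxy-5-(4-methylpentyl)-4,6-bis[(trimethylsilyl)oxy]cyclohexa-1,4-dien-1-yl}methanone (racemic cycloadduct, not isolated) | COC1(O[Si](C)(C)C)C(CCCC(C)C)=C(O[Si](C)(C)C)CC=C1C(=O)c1cc(Cl)c(Cl)[nH]1 | intermediate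
12 | (4,5-dichloro-1H-pyrrol-2-yl){2-hydroxy-3-(4-methylpentyl)-4-[(trimethylsilyl)oxy]phenyl}methanone (not isolated) | CC(C)CCCc1c(O[Si](C)(C)C)ccc(C(=O)c2cc(Cl)c(Cl)[nH]2)c1O | intermediate
13 | (4,5-dichloro-1H-pyrrol-2-yl)[2,4-dihydroxy-3-(4-methylpentyl)phenyl]methanone | CC(C)CCCc1c(O)ccc(C(=O)c2cc(Cl)c(Cl)[nH]2)c1O | target

**Totals**
Total step count: 6. Longest linear sequence: 4 steps (steps 1, 2, 3, 6); the other branch is steps 4, 5, 6.

**Three steps most likely to fail, with fallbacks**

Step 6 (highest risk). The acidic pyrrole N–H of 10 may protonate the ketene acetal diene or start aza-Michael oligomerisation of the ynone, and a Mukaiyama–Michael addition without ring closure may compete. The fallback masks the nitrogen; it sets out from 8 and comes back to the route at 13. Compound 8 is treated with Boc2O and catalytic 4-(dimethylamino)pyridine in MeCN to give tert-butyl 2,3-dichloro-5-[methoxy(methyl)carbamoyl]-1H-pyrrole-1-carboxylate F1. Addition of 9 (1.3 equiv, THF, −40 °C, inverse quench into cold aq NaHSO4) gives tert-butyl 2,3-dichloro-5-(prop-2-ynoyl)-1H-pyrrole-1-carboxylate F2. Heating F2 with 5 in toluene at 60 °C gives the racemic N-Boc cyclohexadiene cycloadduct F3, which loses methoxytrimethylsilane in the flask to give the N-Boc aryl silyl ether F4. CF3CO2H in CH2Cl2 at 23 °C then removes the Boc group and the silyl ether to give 13.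

Step 5. The N-magnesiated Weinreb amide is a poor electrophile, and the terminal ynone is prone to conjugate addition of the liberated hydroxylamine. The fallback changes the oxidation-state logic; it sets out from 8 and comes back at 10. Reduction of 8 with LiAlH4 (THF, −20 °C) gives 4,5-dichloro-1H-pyrrole-2-carbaldehyde F5, which removes the amine before any ynone exists. Addition of 9 (2.5 equiv, THF, 0 °C) to this more electrophilic aldehyde gives racemic 1-(4,5-dichloro-1H-pyrrol-2-yl)prop-2-yn-1-ol F6. Oxidation with MnO2 in CH2Cl2 at 23 °C destroys the carbinol stereocentre and gives 10.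

Step 3. The hindered bis(silyloxy)diene 5 is hydrolytically labile and may suffer C-silylation or incomplete γ-deprotonation. The fallback uses a more robust Brassard-type diene and ends with a demethylation; it sets out from 3 and comes back at 13. Compound 3 with HC(OMe)3 and catalytic p-toluenesulfonic acid in MeOH gives the racemic ketal methyl 3,3-dimethoxy-2-(4-methylpentyl)butanoate F7. Heating F7 with the same acid while distilling out methanol gives methyl 3-methoxy-2-(4-methylpentyl)but-2-enoate F8 (E/Z mixture). LiN(iPr)2 then TMSCl (THF, −78 °C) gives 1,3-dimethoxy-2-(4-methylpentyl)-1-[(trimethylsilyl)oxy]buta-1,3-diene F9. Cycloaddition of F9 with 10 (toluene, 80 °C) gives the racemic cyclohexadiene cycloadduct F10, which loses methoxytrimethylsilane to give (4,5-dichloro-1H-pyrrol-2-yl)[2-hydroxy-4-methoxy-3-(4-methylpentyl)phenyl]methanone F11. BBr3 in CH2Cl2 (−78 → 0 °C) cleaves the aryl methyl ether to give 13.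

**Further compounds**
F1 | step 6 | tert-butyl 2,3-dichloro-5-[methoxy(methyl)carbamoyl]-1H-pyrrole-1-carboxylate | CON(C)C(=O)c1cc(Cl)c(Cl)n1C(=O)OC(C)(C)C
F2 | step 6 | tert-butyl 2,3-dichloro-5-(prop-2-ynoyl)-1H-pyrrole-1-carboxylate | C#CC(=O)c1cc(Cl)c(Cl)n1C(=O)OC(C)(C)C
F3 | step 6 | tert-butyl 2,3-dichloro-5-{[6-methoxy-5-(4-methylpentyl)-4,6-bis(trimethylsilyloxy)cyclohexa-1,4-dien-1-yl]carbonyl}-1H-pyrrole-1-carboxylate (racemic) | COC1(O[Si](C)(C)C)C(CCCC(C)C)=C(O[Si](C)(C)C)CC=C1C(=O)c1cc(Cl)c(Cl)n1C(=O)OC(C)(C)C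
F4 | step 6 | tert-butyl 2,3-dichloro-5-{2-hydroxy-3-(4-methylpentyl)-4-[(trimethylsilyl)oxy]benzoyl}-1H-pyrrole-1-carboxylate | CC(C)CCCc1c(O[Si](C)(C)C)ccc(C(=O)c2cc(Cl)c(Cl)n2C(=O)OC(C)(C)C)c1O
F5 | step 5 | 4,5-dichloro-1H-pyrrole-2-carbaldehyde | O=Cc1cc(Cl)c(Cl)[nH]1
F6 | step 5 | 1-(4,5-dichloro-1H-pyrrol-2-yl)prop-2-yn-1-ol (racemic) | C#CC(O)c1cc(Cl)c(Cl)[nH]1
F7 | step 3 | methyl 3,3-dimethoxy-2-(4-methylpentyl)butanoate (racemic) | COC(C)(OC)C(CCCC(C)C)C(=O)OC
F8 | step 3 | methyl 3-methoxy-2-(4-methylpentyl)but-2-enoate (E/Z mixture) | COC(C)=C(CCCC(C)C)C(=O)OC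
F9 | step 3 | 1,3-dimethoxy-2-(4-methylpentyl)-1-[(trimethylsilyl)oxy]buta-1,3-diene | C=C(OC)C(CCCC(C)C)=C(OC)O[Si](C)(C)C
F10 | step 3 | (4,5-dichloro-1H-pyrrol-2-yl){4,6-dimethoxy-5-(4-methylpentyl)-6-[(trimethylsilyl)oxy]cyclohexa-1,4-dien-1-yl}methanone (racemic) | COC1=C(CCCC(C)C)C(OC)(O[Si](C)(C)C)C(C(=O)c2cc(Cl)c(Cl)[nH]2)=CC1
F11 | step 3 | (4,5-dichloro-1H-pyrrol-2-yl)[2-hydroxy-4-methoxy-3-(4-methylpentyl)phenyl]methanone | COc1ccc(C(=O)c2cc(Cl)c(Cl)[nH]2)c(O)c1CCCC(C)C
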